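The plan rests on disconnecting the C14–C17 bond of ring E, the ester-bearing cyclopentane (locants defined below). With rings A–D closed, the tetrasubstituted ring-fusion alkene C12=C13 and an allylic carbonate at C14 are ionised by zerovalent palladium to a π-allyl unit whose central carbon C13 carries, through quaternary C20, the propanoate arm; its enolate carbon C17 attacks C14. One operation thus closes the last ring and sets C14 by double inversion, mirroring the ring-closing half of a trimethylenemethane [3+2] cycloaddition. The precursor is a tetracyclic allylic carbonate built from cycloheptane-1,3-dione by Michael addition, double Mannich annulation, Nazarov cyclisation and spiro-dihydropyran assembly.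

Key step: step 14

Remark on locants: C1–C2 ethyl; C3=C4 enol ether; C5; C6 spiro carbon; C7 OCH2; O8; C9 ring CH next to C6; C10; C11; C12=C13 ring-fusion alkene; C14 allylic CH; C15; C16; C17 CH(CO2Me); C18 ester carbon; C19; C20 quaternary carbon bonded to C19, C13, C6 and C21; C21 and C24 NCH2; N22; C23 NCH3. Ring A is the dihydropyran, ring B the piperidine, ring C the cycloheptene, ring D the cyclopentene, ring E the ester-bearing cyclopentane. In these locants the target is 6R,9S,14R,17R,20R.

Remark on the resolution: amine 7 is drawn with the absolute configuration the target requires; which of the two separated enantiomers it is must be established, for example by X-ray analysis of a salt.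

Step 1
Reactants: 1 cycloheptane-1,3-dione; 2 methyl acrylate
Product: 3 methyl 3-(2,6-dioxocycloheptyl)propanoate
Conditions: 1,8-diazabicyclo[5.4.0]undec-7-ene (DBU, 0.1 equiv), MeCN, 25 °C
Reagents that add atoms: none
Why: Base-catalysed Michael addition of the acidic CH between the two carbonyls (future C20) to the acrylate installs C19, C17 and the ester in one step; no stereocentre is formed.

Step 2
Reactants: 3 methyl 3-(2,6-dioxocycloheptyl)propanoate; 4 methylamine; 5 formaldehyde
Product: 6 racemic methyl 3-(8-methyl-2,10-dioxo-8-azabicyclo[4.3.1]decan-1-yl)propanoate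
Conditions: MeNH2 (2 M in MeOH, 1.05 equiv), (CH2O)n (2.2 equiv), AcOH, MeOH, 65 °C
Reagents that add atoms: formaldehyde (second equivalent), C=O
Why: Double Mannich annulation that consumes one methylamine and two formaldehyde units (they become C21 and C24), in which the methyleneiminium ion first alkylates C20 and a second iminium on nitrogen then closes ring B onto the α′-carbon C9, the one-atom ketone bridge (C6) enforcing the cis relation of C20 and C9; the two α′-carbons are enantiotopic, so the product should be racemic.

Step 3
Reactants: 6 racemic bicyclic amino diketone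
Product: 7 (1R,6R)-enantiomer of 6
Conditions: preparative supercritical-fluid chromatography on amylose tris(3,5-dimethylphenylcarbamate), CO2/MeOH with 0.1% Et2NH
Reagents that add atoms: none
Why: Chromatographic resolution of the basic amine on a chiral stationary phase should deliver the enantiomer in which C20 and C9 are configured as in the target.

Step 4
Reactants: 7 (1R,6R)-amino diketone
Product: 8 C12=C13 enol triflate with the C6 bridge ketone intact
Conditions: KN(SiMe3)2 (1.05 equiv), THF, −78 °C; PhNTf2, −78 → 0 °C
Reagents that add atoms: N-phenylbis(trifluoromethanesulfonimide), O=S(=O)(N(c1ccccc1)S(=O)(=O)C(F)(F)F)C(F)(F)F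
Why: Kinetic enolate O-triflation; enolisation can only run toward C12, because C20 is quaternary and the bridge ketone C6 cannot enolise without a bridgehead alkene, and the ketone is more acidic than the ester.

Step 5
Reactants: 8 enol triflate; 9 (methoxymethyl)triphenylphosphonium chloride
Product: 11 C6-formyl compound (both C6 epimers), via enol ether 10 (not isolated)
Conditions: 9, KN(SiMe3)2, THF, 0 → 40 °C; then 2 M aq. HCl, THF, 25 °C
Reagents that add atoms: water, O
Why: Wittig methoxymethylenation of the only remaining, non-enolisable ketone and acid hydrolysis of the enol ether amount to a one-carbon homologation that adds C5 as an aldehyde; the C6 configuration is irrelevant because C6 is enolised again in step 6.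

Step 6
Reactants: 11 C6-formyl compound; 5 formaldehyde
Product: 13 C6 quaternary acetoxymethyl aldehyde, via hydroxymethyl aldehyde 12 (not isolated)
Conditions: 37% aq. CH2O, Et3N (0.3 equiv), THF, 45 °C; then Ac2O, pyridine, 4-(dimethylamino)pyridine (DMAP, cat.), CH2Cl2, 25 °C
Reagents that add atoms: acetic anhydride, CC(=O)OC(C)=O
Why: Amine-catalysed crossed aldol (hydroxymethylation) of the α-branched aldehyde with the smallest carbon electrophile builds quaternary C6 next to quaternary C20; the enol should be attacked on the face turned to the seven-membered bridge (one axial hydrogen at C10 and the flat sp2 carbon C13) in preference to the piperidine face (two axial hydrogens at C21 and C24), which places C7 syn to ring C, and acetylation caps the alcohol for steps 9 and 10.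

Step 7
Reactants: 13 acetoxymethyl aldehyde; 14 diethyl (2-oxobutyl)phosphonate
Product: 15 (E)-enone (C5=C4 conjugated to the C3 ethyl ketone)
Conditions: 14, NaH, THF, 0 → 50 °C
Reagents that add atoms: none
Why: Horner–Wadsworth–Emmons olefination of the neopentyl aldehyde, which has no α-hydrogen, adds C4, C3 and the ethyl group as an (E)-enone.

Step 8
Reactants: 15 (E)-enone
Product: 17 saturated ethyl ketone (3-oxopentyl arm on C6), via triethylsilyl enol ether 16 (not isolated)
Conditions: Et3SiH, RhCl(PPh3)3 (2 mol%), benzene, 50 °C; then 1 M aq. HCl, THF, 0 °C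
Reagents that add atoms: none
Why: RhCl(PPh3)3-catalysed 1,4-hydrosilylation of the enone and hydrolysis of the silyl enol ether is a conjugate reduction that should leave the vinyl triflate, both esters and the amine untouched.

Step 9
Reactants: 17 ethyl ketone enol triflate; 18 tributyl(vinyl)stannane
Product: 19 cross-conjugated divinyl ketone (C13–C14(=O)–C15=C16)
Conditions: CO (1 atm), 18, Pd(PPh3)4 (5 mol%), LiCl, THF, 60 °C
Reagents that add atoms: carbon monoxide, [C-]#[O+]
Why: Carbonylative Stille coupling, in which oxidative addition of zerovalent palladium into the vinyl triflate, CO insertion and transmetalation with the vinylstannane give the dienone.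

Step 10
Reactants: 19 divinyl ketone
Product: 20 ring D cyclopentenone (C14=O, C12=C13)
Conditions: HBF4·OEt2 (3 equiv), CH2Cl2, 0 → 25 °C; aq. NaHCO3
Reagents that add atoms: none
Why: Nazarov cyclisation, a conrotatory 4π-electrocyclisation of the hydroxypentadienyl cation that forms the C12–C16 bond; proton loss toward the more substituted position gives the tetrasubstituted C12=C13 enone without a new stereocentre, and the protonated amine, acetate and saturated ketone are spectators.

Step 11
Reactants: 20 cyclopentenone acetate
Product: 22 tetracyclic enone carrying ring A, via hydroxy ketone 21 (not isolated)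
Conditions: K2CO3 (0.2 equiv), MeOH, 25 °C; evaporate; then p-TsOH·H2O (1.1 equiv), benzene, 4 Å molecular sieves, 80 °C; aq. NaHCO3
Reagents that add atoms: none
Why: Methanolysis of the acetate frees the C7 hydroxyl, which forms the six-membered hemiketal with the saturated ethyl ketone (far more electrophilic than the conjugated C14 ketone), and acid-catalysed cyclodehydration under equilibrating conditions should give the endocyclic, trisubstituted enol ether.

Step 12
Reactants: 22 tetracyclic enone
Product: 23 (14S)-allylic alcohol, hydroxyl on the face of C6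
Conditions: (R)-Me-CBS oxazaborolidine [(R)-1-methyl-3,3-diphenyltetrahydro-1H,3H-pyrrolo[1,2-c][1,3,2]oxazaborole] (0.3 equiv), catecholborane, toluene, −78 °C; aq. NaOH
Reagents that add atoms: none
Why: Corey–Bakshi–Shibata reduction, in which the (R)-catalyst binds the carbonyl with the substituted alkene carbon C13 as the large group and delivers hydride to the Re face (the face of C21, which is also the face away from the quaternary spiro carbon C6); catecholborane at −78 °C should not touch the enol ether or the ester.

Step 13
Reactants: 23 (14S)-allylic alcohol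
Product: 24 (14S)-allylic tert-butyl carbonate
Conditions: Boc2O, DMAP (0.2 equiv), MeCN, 25 °C
Reagents that add atoms: di-tert-butyl dicarbonate, CC(C)(C)OC(=O)OC(=O)OC(C)(C)C
Why: DMAP-catalysed O-acylation gives a carbonate leaving group without α-hydrogens and with retention at C14.

Step 14
Reactants: 24 allylic tert-butyl carbonate
Product: 26 pentacyclic ester expected mainly as the C17 epimer of the target (17S), via lithium ester enolate 25 (not isolated)
Conditions: LiN(SiMe3)2 (1.1 equiv), THF, −78 °C; then Pd(PPh3)4 (10 mol%), −78 → 25 °C; aqueous work-up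
Reagents that add atoms: none
Why: Tsuji–Trost allylic alkylation with a preformed ester enolate: LiN(SiMe3)2 removes the only acidic proton (C17–H) to give 25, zerovalent palladium ionises the carbonate anti to the leaving group (loss of CO2 and tert-butoxide) to a π-allyl complex spanning C12–C13–C14 with the metal on the C21 face, and the enolate carbon attacks C14 from the opposite face. The closest known reaction type is the ring-closing half of a palladium trimethylenemethane [3+2] cycloaddition, where a nucleophile tethered to the central allyl carbon collapses onto an allyl terminus. Ring E closes in a 5-exo manner with respect to the departing C14–Pd bond and leaves C12=C13 exocyclic to the new ring. C14 is controlled by the carbinol configuration from step 12 through double inversion (net retention), so C17 enters on the face of C6; at C17 the ester is expected to take the less hindered position cis to H14, any target formed alongside being carried on. The step needs regioselectivity for C14 over C12, secured by the two-atom tether, which lies anti to C12 and can only reach C14, and chemoselective enolisation, secured because the enol ether, carbonate and amine carry no comparably acidic hydrogen.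

Step 15
Reactants: 26 pentacyclic ester (C17 epimer, with any target)
Product: 28 target CNP0159589.3, via lithium enolate 27 (not isolated)
Conditions: LiN(iPr)2 (1.5 equiv), THF, −78 °C; then AcOH in THF, −78 °C; aq. NaHCO3
Reagents that add atoms: none
Why: Deprotonation to the planar ester enolate and kinetic protonation from the less hindered face of ring E (the face of H14 and C21, away from the spiro carbon C6) should place H17 cis to H14 and so give the target configuration at C17; the amine released from the base buffers the acid and protects the enol ether.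

Compound list
1 | cycloheptane-1,3-dione | O=C1CCCCC(=O)C1 | starting material
2 | methyl acrylate | C=CC(=O)OC | starting material
3 | methyl 3-(2,6-dioxocycloheptyl)propanoate | COC(=O)CCC1C(=O)CCCCC1=O | intermediate
4 | methylamine | CN | starting material
5 | formaldehyde (as paraformaldehyde or formalin) | C=O | starting material
6 | racemic methyl 3-(8-methyl-2,10-dioxo-8-azabicyclo[4.3.1]decan-1-yl)propanoate (relative configuration fixed by the bridge) | COC(=O)CCC12CN(C)CC(CCCC1=O)C2=O | intermediate
7 | methyl 3-[(1R,6R)-8-methyl-2,10-dioxo-8-azabicyclo[4.3.1]decan-1-yl]propanoate (C20 and C9 as in the target) | COC(=O)CC[C@@]12CN(C)C[C@@H](CCCC1=O)C2=O | intermediate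
8 | methyl 3-[(1R,6R)-8-methyl-10-oxo-2-(trifluoromethylsulfonyloxy)-8-azabicyclo[4.3.1]dec-2-en-1-yl]propanoate (C12=C13 enol triflate) | COC(=O)CC[C@@]12CN(C)C[C@@H](CCC=C1OS(=O)(=O)C(F)(F)F)C2=O | intermediate
9 | (methoxymethyl)triphenylphosphonium chloride | COC[P+](c1ccccc1)(c1ccccc1)c1ccccc1.[Cl-] | starting material
10 | enol ether of 8 with C6=CH–OMe (E/Z mixture) | COC(=O)CC[C@@]12CN(C)C[C@@H](CCC=C1OS(=O)(=O)C(F)(F)F)C2=COC | intermediate
11 | C6-formyl enol triflate, mixture of C6 epimers | COC(=O)CC[C@@]12CN(C)C[C@@H](CCC=C1OS(=O)(=O)C(F)(F)F)C2C=O | intermediate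
12 | C6 quaternary aldehyde with CH2OH (C7) on the face of ring C and CHO (C5) on the piperidine face | COC(=O)CC[C@@]12CN(C)C[C@@H](CCC=C1OS(=O)(=O)C(F)(F)F)[C@@]2(C=O)CO | intermediate
13 | acetate of 12 | COC(=O)CC[C@@]12CN(C)C[C@@H](CCC=C1OS(=O)(=O)C(F)(F)F)[C@@]2(C=O)COC(C)=O | intermediate
14 | diethyl (2-oxobutyl)phosphonate | CCC(=O)CP(=O)(OCC)OCC | starting material
15 | (E)-enone: C6 bears CH2OAc and (E)-CH=CH–C(=O)Et | COC(=O)CC[C@@]12CN(C)C[C@@H](CCC=C1OS(=O)(=O)C(F)(F)F)[C@@]2(/C=C/C(=O)CC)COC(C)=O | intermediate
16 | triethylsilyl enol ether from 1,4-hydrosilylation of 15 | COC(=O)CC[C@@]12CN(C)C[C@@H](CCC=C1OS(=O)(=O)C(F)(F)F)[C@@]2(CC=C(CC)O[Si](CC)(CC)CC)COC(C)=O | intermediate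
17 | ethyl ketone: C6 bears CH2OAc (syn to ring C) and 3-oxopentyl (syn to ring B); C13 enol triflate | COC(=O)CC[C@@]12CN(C)C[C@@H](CCC=C1OS(=O)(=O)C(F)(F)F)[C@@]2(CCC(=O)CC)COC(C)=O | intermediate
18 | tributyl(vinyl)stannane | C=C[Sn](CCCC)(CCCC)CCCC | starting material
19 | divinyl ketone: acryloyl group on C13 of the cycloheptene | COC(=O)CC[C@@]12CN(C)C[C@@H](CCC=C1C(=O)C=C)[C@@]2(CCC(=O)CC)COC(C)=O | intermediate
20 | tricyclic cyclopentenone (rings B, C, D; C14=O, C12=C13) with CH2OAc and 3-oxopentyl on C6 | COC(=O)CC[C@@]12CN(C)C[C@@H](CCC3=C1C(=O)CC3)[C@@]2(CCC(=O)CC)COC(C)=O | intermediate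
21 | δ-hydroxy ketone from 20 (in equilibrium with its six-membered hemiketal) | COC(=O)CC[C@@]12CN(C)C[C@@H](CCC3=C1C(=O)CC3)[C@@]2(CCC(=O)CC)CO | intermediate
22 | tetracyclic enone with rings A–D (6-ethyl-3,4-dihydro-2H-pyran spiro at C6; C14=O) | COC(=O)CC[C@@]12CN(C)C[C@@H](CCC3=C1C(=O)CC3)[C@]21CC=C(CC)OC1 | intermediate
23 | (14S)-allylic alcohol of 22, OH on the face of C6 | COC(=O)CC[C@@]12CN(C)C[C@@H](CCC3=C1[C@@H](O)CC3)[C@]21CC=C(CC)OC1 | intermediate
24 | (14S)-allylic tert-butyl carbonate | COC(=O)CC[C@@]12CN(C)C[C@@H](CCC3=C1[C@@H](OC(=O)OC(C)(C)C)CC3)[C@]21CC=C(CC)OC1 | intermediate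
25 | lithium enolate of the methyl ester of 24 (C17=C18) | [Li+].COC([O-])=CC[C@@]12CN(C)C[C@@H](CCC3=C1[C@@H](OC(=O)OC(C)(C)C)CC3)[C@]21CC=C(CC)OC1 | intermediate
26 | 17-epi target (6R,9S,14R,17S,20R), ester cis to H14 | CCC1=CC[C@@]2(CO1)[C@@H]1CCC3=C4[C@H](CC3)[C@@H](C(=O)OC)C[C@@]42CN(C)C1 | intermediate
27 | lithium enolate of the pentacyclic ester (C17=C18) | [Li+].CCC1=CC[C@@]2(CO1)[C@@H]1CCC3=C4[C@H](CC3)C(=C([O-])OC)C[C@@]42CN(C)C1 | intermediate
28 | CNP0159589.3 (6R,9S,14R,17R,20R) | CCC1=CC[C@@]2(CO1)[C@@H]1CCC3=C4[C@H](CC3)[C@H](C(=O)OC)C[C@@]42CN(C)C1 | target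

Total step count: 15
Longest linear sequence: 15 steps, from cycloheptane-1,3-dione (1) to 28.

Steps most likely to fail

Step 14 (key step). The π-allyl intermediate may lose a proton to give a ring D cyclopentadiene instead of being alkylated, or the hard lithium enolate may be delivered through the metal so that C17 ends on the wrong face of C14. The fallback drops palladium for a direct displacement. Setting out from enone 22, (S)-Me-CBS oxazaborolidine and catecholborane would give the C14-epimeric allylic alcohol F1. ClP(O)(OEt)2 and pyridine would convert it into the allylic diethyl phosphate F2. KN(SiMe3)2 in THF (−78 → 0 °C) would then close ring E by intramolecular SN2 alkylation of the ester enolate (5-exo-tet, inversion at C14), rejoining the route at 26.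

Step 6. Formaldehyde may attack the C6 enol with a facial preference opposite to the one predicted, which would invert the spiro centre. The fallback introduces the two arms in the reverse order, so that the same bias gives the required centre. Setting out from aldehyde 11, conjugate addition to ethyl vinyl ketone (pyrrolidine cat., MeCN) would give keto aldehyde F3. LiAlH(OtBu)3 at −78 °C would reduce only the aldehyde to hydroxy ketone F4. Acetylation (Ac2O, pyridine) returns to ketone 17, and steps 7 and 8 are skipped.

Step 5. The bulky phosphorus ylide may fail to add to the doubly α-branched bridge ketone, or may attack the triflate sulfur instead. The fallback uses a smaller sulfur ylide and an epoxide rearrangement. Setting out from 8, dimethylsulfonium methylide (Me3SI, KN(SiMe3)2, THF, 0 °C) would give spiro-epoxide F5, which MgBr2·OEt2 should isomerise by Meinwald rearrangement (hydride shift) to aldehyde 11.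

Further compounds
F1 | step 14 | (14R)-allylic alcohol, C14 epimer of 23 | COC(=O)CC[C@@]12CN(C)C[C@@H](CCC3=C1[C@H](O)CC3)[C@]21CC=C(CC)OC1
F2 | step 14 | (14R)-allylic diethyl phosphate | COC(=O)CC[C@@]12CN(C)C[C@@H](CCC3=C1[C@H](OP(=O)(OCC)OCC)CC3)[C@]21CC=C(CC)OC1
F3 | step 6 | keto aldehyde: C6 bears CHO (syn to ring C) and 3-oxopentyl (syn to ring B) | COC(=O)CC[C@@]12CN(C)C[C@@H](CCC=C1OS(=O)(=O)C(F)(F)F)[C@]2(C=O)CCC(=O)CC
F4 | step 6 | hydroxy ketone: C6 bears CH2OH and 3-oxopentyl | COC(=O)CC[C@@]12CN(C)C[C@@H](CCC=C1OS(=O)(=O)C(F)(F)F)[C@]2(CO)CCC(=O)CC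
F5 | step 5 | spiro-epoxide at C6 of enol triflate 8 | COC(=O)CC[C@@]12CN(C)C[C@@H](CCC=C1OS(=O)(=O)C(F)(F)F)C21CO1
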